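**Conventions.** Quinone locants: C1 and C4 are the carbonyl carbons, C2 carries the methyl group, C3 carries the chain, C4a/C8a are the fusion carbons. Ring A is the benzo ring and ring B the quinone ring. Chain carbons are C1'–C32'. The carbons of solanesol are S1 (CH2OH) to S36. The quinone locants are also used for the four-membered-ring precursor 12 (C1 = carbinol carbon, C4 = ring ketone carbon).

**Remark on the chemistry.** Benzocyclobutene-1,2-dione (10) is assumed to be purchasable and solanesol (1) to be the natural all-E nonaprenol.

## Analysis of the target

Menaquinone-8 (16) is a 2,3-disubstituted 1,4-naphthoquinone in which benzo ring A is fused at C4a/C8a to quinone ring B, which carries a methyl group on C2 and a C40 octaprenyl chain on C3. There is no stereogenic carbon; the stereochemistry lies in seven trisubstituted chain alkenes (C2'=C3', C6'=C7' … C26'=C27'), each E and each independent of the others, followed by the terminal isopropylidene unit. The quinone is sensitive to base (deprotonation at C1' leads to chromenols), to light and to nucleophiles. Its reduced form, menaquinol-8 (15), is air-sensitive and cyclises to a chromanol in acid, and the chain alkenes cyclise or migrate in acid and react with electrophilic oxidants. The difficulty is the C3–C1' junction. Attaching a polyprenyl unit to a preformed naphthalene core through an allyl cation equivalent erodes the C2'=C3' geometry and gives positional isomers, Z isomers of so lipophilic a compound are hard to remove, and the C40 alcohol is not a commodity whereas the C45 alcohol 1 is. The feature used here is that C2 with its methyl group, C3 and the whole chain form a C43 unit that maps atom for atom onto S3–S36 of 1 (S3 = C2, the S3 methyl = the C2 methyl, S4 = C3, S5 = C1'), that is, 1 without S1 and S2. The C3–C1' bond and all seven E alkenes are therefore inherited, and only C1, C4 and ring A, a symmetric C8 phthaloyl unit, remain to be added.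

## Retrosynthetic reasoning

**16 to 15.** No carbon–carbon bond is changed; the quinone is taken back to the hydroquinone. The ring-forming step delivers ring B at the hydroquinone oxidation level, so the last forward operation is a mild, neutral two-electron oxidation that the chain tolerates.

**15 to 12.** The C3–C4 bond of ring B is cut and C4 is reconnected to C1, contracting ring B to the four-membered ring of 12. This is the place to cut because the forward bond formation joins a ketene carbon (C4) to an alkene carbon (C3) held in the same six-atom array, with no external electrophile, acid or base. C1 is bonded to C2 from the outset, so methyl and chain cannot exchange positions. The gain is a complete ring B with both oxygens in place. Forward, the four-membered ring must open to 13 with the hydroxyl turned outward, close to 14 faster than the ketene can react otherwise, and enolise to 15, while the chain survives heating.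

**12 to 11 and 10.** The C1–C2 bond is cut. C1 is a tertiary carbinol carbon next to an sp2 carbon, the retron for addition of an alkenyl metal to a ketone. Because 10 is symmetric, either carbonyl gives the same adduct, and one C8 reagent supplies C1, C4 and ring A. Forward, the addition must stop at the mono-adduct and the alkoxide must be protonated before it can cleave the strained ring.

**11 to 9, 8, 6 and 4.** These are functional-group changes at S3 without any new carbon–carbon bond. The real issue is the position of the double bond: it must lie between S3 and S4, not between S3 and the methyl carbon, which is where kinetic deprotonation would put it. The enolate is therefore formed under equilibrating conditions (5) and fixed as the silyl enol ether 6. The enolate is then regenerated without a proton source (7) and sulfonylated to the enol triflate 8. Palladium-catalysed stannylation gives 9, and tin–lithium exchange gives 11. The geometry of the new alkene does not matter, because C3 becomes an aromatic carbon.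

**4 to 2 and 1.** The S2=S3 double bond of 1 is cut. It is the only one of nine alkenes that can be addressed selectively, because the neighbouring hydroxyl directs an epoxidation to it. Oxidative glycol cleavage of 2 by way of 3 then removes S1 and S2 and leaves S3 as the methyl ketone carbon of 4, the future C2 with its methyl group. Forward, only this alkene may be oxidised and the cleavage must not bring acid-induced changes to the chain.

## Alternatives that were turned down

**Alternative 1:** Ring B is cut at both bonds to ring A (C1–C8a and C4–C4a), leaving 3-methyl-4-octaprenylfuran (A1) and benzyne (A3). Forward, fluoride would trigger elimination in the aryne precursor A2, which is 2-(trimethylsilyl)phenyl triflate, and release A3; this adds across the 2- and 5-positions of A1 in a [4+2] cycloaddition to give the oxygen-bridged adduct A4.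
- For it: aryne–furan cycloadditions run at room temperature under nearly neutral conditions, A2 is a shelf reagent, A3 is symmetric, and the chain carbons could again be traced to 1. On mildness of the key step it is stronger than a thermolysis near 140 °C.
- Against it: A3 is an indiscriminate electrophile, and the chain offers eight trisubstituted alkenes with allylic hydrogens for ene reactions. A1 has the least accessible furan substitution pattern and would need several steps from 4. A4 holds only one oxygen, so it must be isomerised by acid to a naphthol such as A5 and then oxidised at the para position, which exposes the chain to acid and to an oxidant after the key step.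
- Comparison: the chosen route accepts the higher temperature and in return delivers both oxygens at the hydroquinone level in a neutral medium, leaving a single mild oxidation.

**Alternative 2:** The C2–C3 bond is cut, leading to a benzene ring with two acyl arms as the bis(trimethylsilyl enol ether) A6. Forward, constant-current anodic oxidation would couple the two enol carbons intramolecularly and close ring B as the 2,3-dihydro-1,4-dione A7, the keto tautomer of 15; its cis/trans mixture is irrelevant because enolisation and oxidation give 16.
- For it: the bond formed is the fully substituted C2–C3 bond, the oxidant is the electrode, and A7 is at the right oxidation level. In that respect it equals the chosen route.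
- Against it: the oxidation potential of silyl enol ethers is not far from that of trisubstituted alkenes, of which the substrate has eight, and the enol radical cation can be intercepted by them or lose an allylic C1' hydrogen. A waxy, highly lipophilic substrate such as A6 dissolves poorly in the polar electrolyte media that electrolysis needs. The diacylbenzene skeleton behind A6 closes by intramolecular aldol reaction to a five-membered ring as soon as it is enolised, and its chain-bearing arm is not delivered by 1 without further degradation.
- Comparison: the chosen route needs no oxidant while the chain faces a reactive intermediate and uses the carbons of 1 as they stand.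

**Alternative 3:** The C1–C2 bond is cut in the manner of the biosynthetic closure of an o-succinylbenzoate. The precursor is the keto diester A8, in which C4 is an aryl ketone, C3 already carries the chain and C2 is the α-carbon of an aliphatic ester. Forward, an alkoxide base in the matching alcohol would drive a Dieckmann condensation of C2 onto the aromatic ester carbonyl (C1), and enolisation would give the aromatic 1,4-dihydroxy-2-naphthoate A9.
- For it: this is the most predictable of the four closures (six-membered ring, made irreversible by aromatisation, basic conditions harmless to the alkenes). On reliability of the key step it is stronger than the chosen ring expansion.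
- Against it: C2 emerges with an ester where the methyl group belongs. Taking an aryl ester down to a methyl group on an air-sensitive naphthalenediol beside an allylic chain costs protection, reduction, activation and deoxygenation, all in the presence of an ortho-prenyl phenol that cyclises readily. A8 also needs the chain put on C3 by alkylation with a C40 electrophile that 1 does not supply.
- Comparison: the chosen route gives up some certainty in the ring closure, but the methyl group and the C3–C1' bond come from 1 and the route ends one step after the key step.

Key step: step 7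

## Route

Step 1
Reactants: 1 solanesol (all-E nonaprenol)
Product: 2 2,3-epoxysolanesol (racemic trans epoxide, 2S*,3S*; the other eight alkenes unchanged)
Conditions: VO(acac)2 (cat.), t-BuOOH (in decane), toluene, 0 °C to rt
Reagents that add atoms: tert-butyl hydroperoxide, CC(C)(C)OO
Why: Hydroxyl-directed vanadium-catalysed epoxidation of an allylic alcohol: the bound alkoxide delivers the peroxide oxygen only to the S2=S3 alkene, and isolated trisubstituted alkenes do not react with t-BuOOH under these conditions; the E alkene gives the trans epoxide as a racemate, and both stereocentres are removed in step 2.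

Step 2
Reactants: 2 2,3-epoxysolanesol
Product: 4 octaprenylacetone (all-E C43 methyl ketone), via triol 3 (not isolated)
Conditions: H5IO6 (2.5 equiv), THF/Et2O, a little H2O, 0 °C to rt
Reagents that add atoms: water, O
Why: Periodic acid cleavage of an epoxide through its glycol (Malaprade reaction): acid-catalysed hydration opens the oxirane at the tertiary carbon S3 to triol 3, and cleavage of both vicinal diol units leaves S3 as the ketone carbon while S1 and S2 leave as formaldehyde and formic acid; periodate does not attack isolated alkenes, and the reagent is in routine use for cleaving epoxides of polyprenoids without cyclisation.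

Step 3
Reactants: 4 octaprenylacetone
Product: 6 internal trimethylsilyl enol ether of 4 (double bond S3=S4; E/Z mixture), via bromomagnesium enolate 5 (not isolated)
Conditions: i-Pr2NMgBr (from EtMgBr and i-Pr2NH), Et2O, 25 °C; then Me3SiCl, Et3N, HMPA, 25 °C
Reagents that add atoms: chlorotrimethylsilane, C[Si](C)(C)Cl
Why: Thermodynamic enolisation with a bromomagnesium dialkylamide: the magnesium enolates equilibrate by proton exchange to the more substituted enolate 5, so O-silylation gives the 2-siloxy-2-ene (Z isomer expected to predominate), not the methyl-derived isomer that a lithium amide would give; the medium is basic throughout, so the chain is not at risk.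

Step 4
Reactants: 6 internal trimethylsilyl enol ether
Product: 8 internal enol triflate (double bond S3=S4; E/Z mixture), via lithium enolate 7 (not isolated)
Conditions: MeLi (1.05 equiv), THF, 0 °C to rt; then PhNTf2, −78 °C to 0 °C; aqueous work-up
Reagents that add atoms: N-phenylbis(trifluoromethanesulfonimide), O=S(=O)(N(c1ccccc1)S(=O)(=O)C(F)(F)F)C(F)(F)F
Why: Cleavage of the O–Si bond by MeLi gives the lithium enolate regiospecifically, and with no proton donor present it cannot equilibrate; O-sulfonylation with PhNTf2 then fixes the double bond position as the enol triflate.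

Step 5
Reactants: 8 internal enol triflate
Product: 9 alkenyltrimethylstannane (Me3Sn on S3; E/Z mixture)
Conditions: Me3SnSnMe3, Pd(PPh3)4 (cat.), LiCl, THF, 65 °C
Reagents that add atoms: hexamethylditin, C[Sn](C)(C)[Sn](C)(C)C
Why: Palladium-catalysed stannylation of an enol triflate (Stille-type coupling with a distannane): oxidative addition of the C–O bond to zerovalent palladium, transmetalation and reductive elimination keep the double bond where it is, and LiCl converts the alkenylpalladium triflate into the chloride, which transmetalates cleanly; the isolated chain alkenes are spectators.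

Step 6
Reactants: 9 alkenyltrimethylstannane, 10 benzocyclobutene-1,2-dione
Product: 12 2-hydroxy-2-(1-methyl-2-octaprenylvinyl)benzocyclobutenone (racemic; E/Z mixture at the new alkene), via alkenyllithium 11 (not isolated)
Conditions: MeLi (0.95 equiv), THF, −78 to −30 °C; then cannulation into 10 (1.5 equiv), THF, −78 °C; aq. NH4Cl at −78 °C
Reagents that add atoms: none
Why: Tin–lithium exchange gives the sp2 carbanion with retention of position and geometry, and inverse addition to excess symmetric dione at −78 °C gives the mono 1,2-adduct because the alkoxide formed deactivates the neighbouring carbonyl; protonation in the cold prevents alkoxide-induced cleavage of the four-membered ring, and the racemic carbinol centre is removed in step 7.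

Step 7
Reactants: 12 2-hydroxy-2-(1-methyl-2-octaprenylvinyl)benzocyclobutenone
Product: 15 menaquinol-8 (2-methyl-3-octaprenylnaphthalene-1,4-diol), via o-quinoid ketene 13 (not isolated), via keto tautomer 14 (not isolated)
Conditions: p-xylene (degassed, 0.01 M), reflux (138 °C), Ar, dark; mesitylene at 160 °C if the opening is slow
Reagents that add atoms: none
Why: This is the benzo-fused case of the thermal rearrangement of 4-alkenyl-4-hydroxycyclobutenones to hydroquinones. Heating breaks the strained C1–C4 σ bond in a conrotatory 4π electrocyclic opening and gives the dearomatised o-quinoid ketene 13; the electron-donating hydroxyl rotates outward, which turns the alkenyl group inward, beside the ketene. Ketene carbon C4 and alkene carbon C3 are then the termini of a cis-configured triene, and a thermal disrotatory 6π electrocyclisation forms the C3–C4 bond, closes the six-membered ring B and restores the aromaticity of ring A, giving 14. Enolisation of 14 removes its only sp3 ring carbon, so no stereocentre persists and both enantiomers and both alkene isomers of 12 converge on 15. The selectivity needed is capture of the ketene by the adjacent alkenyl carbon ahead of the hydroxyl (lactone formation) or a chain alkene; the outward rotation of the hydroxyl secures the first and the intramolecular six-atom array secures the second. The medium is neutral and free of electrophiles, so the seven E alkenes should neither migrate nor cyclise, and exclusion of air keeps 15 from oxidising during the heating. Relief of four-ring strain and formation of the aromatic naphthalenediol drive the sequence.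

Step 8
Reactants: 15 menaquinol-8 (carried on without purification)
Product: 16 menaquinone-8
Conditions: Ag2O, MgSO4, Et2O, rt, dark
Reagents that add atoms: none
Why: Two-electron oxidation of a hydroquinone to the quinone by Ag2O under neutral, anhydrous conditions; the chain alkenes are inert, and the absence of base avoids chromenol formation from the product.

## Compound list

1 | solanesol, (2E,6E,10E,14E,18E,22E,26E,30E)-3,7,11,15,19,23,27,31,35-nonamethylhexatriaconta-2,6,10,14,18,22,26,30,34-nonaen-1-ol | CC(C)=CCC/C(C)=C/CC/C(C)=C/CC/C(C)=C/CC/C(C)=C/CC/C(C)=C/CC/C(C)=C/CC/C(C)=C/CC/C(C)=C/CO | starting material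
2 | 2,3-epoxysolanesol, racemic trans epoxide (2S*,3S*; one enantiomer drawn) | CC(C)=CCC/C(C)=C/CC/C(C)=C/CC/C(C)=C/CC/C(C)=C/CC/C(C)=C/CC/C(C)=C/CC/C(C)=C/CC[C@]1(C)O[C@H]1CO | intermediate
3 | (6E,10E,14E,18E,22E,26E,30E)-3,7,11,15,19,23,27,31,35-nonamethylhexatriaconta-6,10,14,18,22,26,30,34-octaene-1,2,3-triol (racemic; configuration at S2 and S3 not specified, both centres are cleaved) | CC(C)=CCC/C(C)=C/CC/C(C)=C/CC/C(C)=C/CC/C(C)=C/CC/C(C)=C/CC/C(C)=C/CC/C(C)=C/CCC(C)(O)C(O)CO | intermediate
4 | octaprenylacetone, (5E,9E,13E,17E,21E,25E,29E)-6,10,14,18,22,26,30,34-octamethylpentatriaconta-5,9,13,17,21,25,29,33-octaen-2-one | CC(C)=CCC/C(C)=C/CC/C(C)=C/CC/C(C)=C/CC/C(C)=C/CC/C(C)=C/CC/C(C)=C/CC/C(C)=C/CCC(C)=O | intermediate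
5 | bromomagnesium enolate of 4, internal (S3=S4; E/Z mixture) | CC(C)=CCC/C(C)=C/CC/C(C)=C/CC/C(C)=C/CC/C(C)=C/CC/C(C)=C/CC/C(C)=C/CC/C(C)=C/CC=C(C)O[Mg]Br | intermediate
6 | 2-(trimethylsilyloxy)-6,10,14,18,22,26,30,34-octamethylpentatriaconta-2,5,9,13,17,21,25,29,33-nonaene (5E…29E; E/Z mixture at C2) | CC(C)=CCC/C(C)=C/CC/C(C)=C/CC/C(C)=C/CC/C(C)=C/CC/C(C)=C/CC/C(C)=C/CC/C(C)=C/CC=C(C)O[Si](C)(C)C | intermediate
7 | lithium enolate of 4, internal (S3=S4; E/Z mixture) | CC(C)=CCC/C(C)=C/CC/C(C)=C/CC/C(C)=C/CC/C(C)=C/CC/C(C)=C/CC/C(C)=C/CC/C(C)=C/CC=C(C)[O-].[Li+] | intermediate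
8 | 6,10,14,18,22,26,30,34-octamethylpentatriaconta-2,5,9,13,17,21,25,29,33-nonaen-2-yl trifluoromethanesulfonate (5E…29E; E/Z mixture at C2) | CC(C)=CCC/C(C)=C/CC/C(C)=C/CC/C(C)=C/CC/C(C)=C/CC/C(C)=C/CC/C(C)=C/CC/C(C)=C/CC=C(C)OS(=O)(=O)C(F)(F)F | intermediate
9 | trimethyl(6,10,14,18,22,26,30,34-octamethylpentatriaconta-2,5,9,13,17,21,25,29,33-nonaen-2-yl)stannane (5E…29E; E/Z mixture at C2) | CC(C)=CCC/C(C)=C/CC/C(C)=C/CC/C(C)=C/CC/C(C)=C/CC/C(C)=C/CC/C(C)=C/CC/C(C)=C/CC=C(C)[Sn](C)(C)C | intermediate
10 | benzocyclobutene-1,2-dione | O=C1C(=O)c2ccccc21 | starting material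
11 | (6,10,14,18,22,26,30,34-octamethylpentatriaconta-2,5,9,13,17,21,25,29,33-nonaen-2-yl)lithium (5E…29E; E/Z mixture at C2) | CC(C)=CCC/C(C)=C/CC/C(C)=C/CC/C(C)=C/CC/C(C)=C/CC/C(C)=C/CC/C(C)=C/CC/C(C)=C/CC=C(C)[Li] | intermediate
12 | 8-hydroxy-8-(6,10,14,18,22,26,30,34-octamethylpentatriaconta-2,5,9,13,17,21,25,29,33-nonaen-2-yl)bicyclo[4.2.0]octa-1,3,5-trien-7-one, i.e. 2-hydroxy-2-(1-methyl-2-octaprenylvinyl)benzocyclobutenone (racemic; 5E…29E; E/Z mixture at the new alkene) | CC(C)=CCC/C(C)=C/CC/C(C)=C/CC/C(C)=C/CC/C(C)=C/CC/C(C)=C/CC/C(C)=C/CC/C(C)=C/CC=C(C)C1(O)C(=O)c2ccccc21 | intermediate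
13 | o-quinoid ketene: 6-[1-hydroxy-2-methyl-3-octaprenylprop-2-enylidene]cyclohexa-2,4-dien-1-ylidene ketene (alkenyl group turned toward the ketene) | CC(C)=CCC/C(C)=C/CC/C(C)=C/CC/C(C)=C/CC/C(C)=C/CC/C(C)=C/CC/C(C)=C/CC/C(C)=C/CC=C(C)C(O)=C1C=CC=CC1=C=O | intermediate
14 | 4-hydroxy-3-methyl-2-octaprenyl-2H-naphthalen-1-one (racemic keto tautomer of 15) | CC(C)=CCC/C(C)=C/CC/C(C)=C/CC/C(C)=C/CC/C(C)=C/CC/C(C)=C/CC/C(C)=C/CC/C(C)=C/CC1C(C)=C(O)c2ccccc2C1=O | intermediate
15 | menaquinol-8, 2-methyl-3-[(all-E)-octaprenyl]naphthalene-1,4-diol | CC(C)=CCC/C(C)=C/CC/C(C)=C/CC/C(C)=C/CC/C(C)=C/CC/C(C)=C/CC/C(C)=C/CC/C(C)=C/Cc1c(C)c(O)c2ccccc2c1O | intermediate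
16 | menaquinone-8, 2-methyl-3-[(all-E)-octaprenyl]naphthalene-1,4-dione | CC(C)=CCC/C(C)=C/CC/C(C)=C/CC/C(C)=C/CC/C(C)=C/CC/C(C)=C/CC/C(C)=C/CC/C(C)=C/CC1=C(C)C(=O)c2ccccc2C1=O | target

## Step count and least certain steps

Total step count: 8. Longest linear sequence: 8 steps from 1; 10 enters in step 6.

**Step 7 (key step).**
- Risk: the hydroxyl may rotate inward during ring opening, which leads to lactonisation of the ketene. The alkene isomer with the chain on the inside closes more slowly, which gives the ketene time to dimerise or be captured intermolecularly. The free hydroquinone can also oxidise and degrade during prolonged heating.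
- Fallback, from 12 to 16: silylate the carbinol (Me3SiCl, imidazole, CH2Cl2) to the O-trimethylsilyl ether F1. The bulky siloxy group, which has no acidic hydrogen, should rotate outward more cleanly and cannot lactonise. Thermolysis as in step 7 then gives the mono-silylated menaquinol F2, which is not air-sensitive, and oxidative desilylation with (NH4)2Ce(NO3)6 in aqueous MeCN/CH2Cl2 at 0 °C returns to the route at 16.

**Step 3.**
- Risk: equilibration of the enolates may be incomplete, so that some methyl-side enol ether is carried forward; it would end as an isomeric quinone that is hard to separate.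
- Fallback, from 6 (as the mixture) to 8: Saegusa–Ito oxidation with Pd(OAc)2 in MeCN/CH2Cl2 converts only the internal enol ether into the conjugated dienone F3, because the methyl-side isomer has no β-hydrogen to eliminate and reverts to 4, which is separated and recycled. Conjugate hydrosilylation of F3 (catalytic [(Ph3P)CuH]6, PhMe2SiH, toluene) delivers hydride to S5 and gives the dimethylphenylsilyl enol ether F4 with the double bond fixed at S3=S4. MeLi and PhNTf2 as in step 4 convert F4 into 8.

**Step 6.**
- Risk: the alkenyllithium may be quenched by proton abstraction from the doubly allylic S5 methylene during the exchange. The dione may also add twice, or the alkoxide may cleave the ring before the quench.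
- Fallback, from 8 and 10 to 12: Nozaki–Hiyama–Kishi coupling (CrCl2, catalytic NiCl2, DMF/THF, rt). The alkenylchromium species formed from the triflate is far less basic than 11, adds to the strained, activated carbonyl of 10, and gives a chromium alkoxide that does not open the ring; aqueous work-up returns 12 directly, without the stannane.

**Step 2.**
- Risk: the acidic reagent may hydrate or cyclise chain alkenes, or cleavage may stop short at the glycol stage.
- Fallback, from 1 to 4: oxidise the allylic alcohol with MnO2 in CH2Cl2 to solanesal F5, then carry out a retro-aldol cleavage (aqueous K2CO3, Bu4NBr, toluene, reflux with removal of the volatile aldehyde), the reaction that converts citral into methylheptenone. This splits off S1–S2 and returns 4 under purely basic conditions.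

## Further compounds

F1 | step 7 | O-trimethylsilyl ether of 12, 2-(1-methyl-2-octaprenylvinyl)-2-(trimethylsilyloxy)benzocyclobutenone (racemic; E/Z mixture) | CC(C)=CCC/C(C)=C/CC/C(C)=C/CC/C(C)=C/CC/C(C)=C/CC/C(C)=C/CC/C(C)=C/CC/C(C)=C/CC=C(C)C1(O[Si](C)(C)C)C(=O)c2ccccc21
F2 | step 7 | 3-methyl-2-octaprenyl-4-(trimethylsilyloxy)naphthalen-1-ol | CC(C)=CCC/C(C)=C/CC/C(C)=C/CC/C(C)=C/CC/C(C)=C/CC/C(C)=C/CC/C(C)=C/CC/C(C)=C/Cc1c(C)c(O[Si](C)(C)C)c2ccccc2c1O
F3 | step 3 | (3E,5E,9E,13E,17E,21E,25E,29E)-6,10,14,18,22,26,30,34-octamethylpentatriaconta-3,5,9,13,17,21,25,29,33-nonaen-2-one | CC(C)=CCC/C(C)=C/CC/C(C)=C/CC/C(C)=C/CC/C(C)=C/CC/C(C)=C/CC/C(C)=C/CC/C(C)=C/C=C/C(C)=O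
F4 | step 3 | internal dimethylphenylsilyl enol ether of 4 (S3=S4; E/Z mixture) | CC(C)=CCC/C(C)=C/CC/C(C)=C/CC/C(C)=C/CC/C(C)=C/CC/C(C)=C/CC/C(C)=C/CC/C(C)=C/CC=C(C)O[Si](C)(C)c1ccccc1
F0 | step 6 | none | none
F5 | step 2 | solanesal, (2E,6E,…,30E)-3,7,11,15,19,23,27,31,35-nonamethylhexatriaconta-2,6,10,14,18,22,26,30,34-nonaenal | CC(C)=CCC/C(C)=C/CC/C(C)=C/CC/C(C)=C/CC/C(C)=C/CC/C(C)=C/CC/C(C)=C/CC/C(C)=C/CC/C(C)=C/C=O
A1 | alternative 1 | 3-methyl-4-[(all-E)-octaprenyl]furan | CC(C)=CCC/C(C)=C/CC/C(C)=C/CC/C(C)=C/CC/C(C)=C/CC/C(C)=C/CC/C(C)=C/CC/C(C)=C/Cc1cocc1C
A2 | alternative 1 | 2-(trimethylsilyl)phenyl trifluoromethanesulfonate | C[Si](C)(C)c1ccccc1OS(=O)(=O)C(F)(F)F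
A3 | alternative 1 | benzyne (1,2-didehydrobenzene) | C1=CC=CC#C1
A4 | alternative 1 | 2-methyl-3-octaprenyl-1,4-dihydro-1,4-epoxynaphthalene (racemic) | CC(C)=CCC/C(C)=C/CC/C(C)=C/CC/C(C)=C/CC/C(C)=C/CC/C(C)=C/CC/C(C)=C/CC/C(C)=C/CC1=C(C)C2OC1c1ccccc12
A5 | alternative 1 | 3-methyl-2-octaprenylnaphthalen-1-ol (one of the two regioisomeric naphthols) | CC(C)=CCC/C(C)=C/CC/C(C)=C/CC/C(C)=C/CC/C(C)=C/CC/C(C)=C/CC/C(C)=C/CC/C(C)=C/Cc1c(C)cc2ccccc2c1O
A6 | alternative 2 | 1-[2-octaprenyl-1-(trimethylsilyloxy)vinyl]-2-[1-(trimethylsilyloxy)prop-1-enyl]benzene | CC(C)=CCC/C(C)=C/CC/C(C)=C/CC/C(C)=C/CC/C(C)=C/CC/C(C)=C/CC/C(C)=C/CC/C(C)=C/CC=C(O[Si](C)(C)C)c1ccccc1C(=CC)O[Si](C)(C)C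
A7 | alternative 2 | 2-methyl-3-octaprenyl-2,3-dihydronaphthalene-1,4-dione (cis/trans mixture) | CC(C)=CCC/C(C)=C/CC/C(C)=C/CC/C(C)=C/CC/C(C)=C/CC/C(C)=C/CC/C(C)=C/CC/C(C)=C/CC1C(C)C(=O)c2ccccc2C1=O
A8 | alternative 3 | methyl 2-(4-methoxy-2-octaprenyl-4-oxobutanoyl)benzoate (racemic) | CC(C)=CCC/C(C)=C/CC/C(C)=C/CC/C(C)=C/CC/C(C)=C/CC/C(C)=C/CC/C(C)=C/CC/C(C)=C/CC(CC(=O)OC)C(=O)c1ccccc1C(=O)OC
A9 | alternative 3 | methyl 1,4-dihydroxy-3-octaprenyl-2-naphthoate | CC(C)=CCC/C(C)=C/CC/C(C)=C/CC/C(C)=C/CC/C(C)=C/CC/C(C)=C/CC/C(C)=C/CC/C(C)=C/Cc1c(C(=O)OC)c(O)c2ccccc2c1O
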